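The summer flask grew slow with its substrate still far from used up: 43.1% stood at 60.0 s, and product had stalled near 57.0%.

common to all: substrate 0.0050 M
- summer: enzyme 0.085 µM; the very flask that is asked about, followed so far
- noon: enzyme 0.17 µM; run made earlier
- flask: enzyme 0.085 µM

| run | time / s | product / % | substrate / % |
|---|---|---|---|
| summer | 12.0 | 32.1 | 67.2 |
| summer | 25.0 | 47.9 | 52.5 |
| summer | 40.0 | 53.8 | 46.0 |
| summer | 50.0 | 56.4 | 44.9 |
| summer | 60.0 | 57.0 | 43.1 |
| noon | 10.0 | 57.4 | 41.2 |
| noon | 30.0 | 90.1 | 9.7 |
| noon | 60.0 | 95.4 | 5.5 |
| noon | 80.0 | 95.0 | 4.1 |
| noon | 120 | 95.8 | 4.5 |

(standard deviation of a reading: 0.5 percentage points)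

- apparent order in enzyme when 10% of the substrate are converted (percent change of the rate of making product for one percent more enzyme charged)

- the analysis behind the earlier runs scatters by 0.5 percentage points, standard deviation

I worked with what was left, not with what was made. Of the final product of the summer flask, 43.7% was still to come at 12.0 s and 16.0% at 25.0 s. A first-order fall through each of these readings gives 14.5 s and 13.6 s. I took the first as the enzyme's life, the time in which the share of final product still to come falls by a factor e. I read that share as the share of enzyme still active (the trade says catalyst deactivation), holding the rate per active enzyme steady.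

Waiting is the first setting. By hand, 3.18% of the final product of the summer flask was still to come at 50.0 s, and its next reading added 0.6 percentage points. Enzyme is the second. By hand, twice the enzyme with the same life gives 56.8% product at 10.0 s, and the noon flask read 57.4%.

At 10% conversion, the summer flask keeps 82.5% of its enzyme active by this rule, and the noon flask, with twice the enzyme and the same life, keeps 91.2%. My order is therefore 1.15, a little above one.

The forecast, holding that “the catalyst is dying rather than equilibrium being reached”, gave 1.6, higher than my figure. The simulation gives 1.2.

    substrate + enzyme → product + enzyme, rate k1*[substrate]*[enzyme]/(1 + ([substrate]/Km1) + ([substrate]/Ksi1)^2) (2.04 mM, 2.93 mM, k = 2.88 × 10⁶ M⁻¹ s⁻¹)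
    enzyme → spent catalyst (k = 0.0710 s⁻¹)

In the summer flask, half of the turnover was done by 10.0 s, sooner than my life of 14.5 s, and at 0.200 min the enzyme stood at 42.7% of its charge. In that flask spent catalyst had reached 98.6% of the catalyst charged by 1.00 min, and substrate stood at 43.5% then and at 42.7% at 20.0 min.

All runs stem from a simulated flask with made-up constants; noise was put on by code.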